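## Retrosynthetic overview

1. Target ⇐ methacrylation of the 8α-alcohol; O8 is carried as a triethylsilyl ether.
2. Ten-membered carbocycle and α-methylene-γ-lactone ⇐ C6–C7 bond by visible-light photoredox/chromium-catalysed intramolecular allylation of the C6 enal by a (Z)-2-(bromomethyl)enoate, then lactonisation.
3. Bromo-enoate ⇐ Morita–Baylis–Hillman reaction and SN2′ bromination at the C7 aldehyde; the C7 and C6 aldehydes ⇐ oxidation of a primary silyl ether and of an allylic alcohol.
4. cis-1,10-Epoxide and C14–OAc ⇐ nucleophilic epoxidation of an (E)-α-alkylidene-γ-butyrolactone anti to its C8 substituent, then reductive lactone opening.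
5. Alkylidene lactone ⇐ aldol condensation of L-glutamic-acid-derived (S)-γ-(hydroxymethyl)-γ-butyrolactone (C7–C10, C14; supplies C8) with the C1–C6 aldehyde from geranyl acetate. Ring order: butyrolactone template (bought, later opened) → oxirane → ten-membered carbocycle → α-methylene-γ-lactone.

Assumption: germacrane numbering (C1–C15) is used for all intermediates; the target is the (1R,6R,7R,8S,10R)-4E isomer written in the SMILES (ring-cis 1,10-epoxide, trans-fused 6,12-lactone); 1, 3 and 15 are bought.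

## Route

Step 1
Reactants: 1 (S)-5-(hydroxymethyl)dihydrofuran-2(3H)-one
Product: 2 (S)-5-[(triethylsilyloxy)methyl]dihydrofuran-2(3H)-one
Conditions: Et3SiCl, imidazole, CH2Cl2, 0 °C
Reagents that add atoms: chlorotriethylsilane, CC[Si](CC)(CC)Cl
Why: Imidazole-promoted silyl ether protection of the primary alcohol; the C8 stereocentre bought with the lactone is untouched.

Step 2
Reactants: 3 geranyl acetate [(2E)-3,7-dimethylocta-2,6-dien-1-yl acetate]
Product: 5 (2E)-3-methyl-6-oxohex-2-en-1-yl acetate, via ozonide 4 (not isolated)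
Conditions: O3 (1.0 equiv), CH2Cl2, −78 °C; then Me2S, −78 → 23 °C
Reagents that add atoms: ozone, [O-][O+]=O
Why: Chemoselective ozonolysis (Criegee mechanism, reductive work-up) of the electron-rich remote olefin, the other olefin being deactivated by its allylic acetate; the E geometry of the future C4=C5 bond is bought with geranyl acetate.

Step 3
Reactants: 2 (S)-5-[(triethylsilyloxy)methyl]dihydrofuran-2(3H)-one; 5 (2E)-3-methyl-6-oxohex-2-en-1-yl acetate
Product: 8 (3E,5S)-3-[(4E)-6-acetoxy-4-methylhex-4-en-1-ylidene]-5-[(triethylsilyloxy)methyl]dihydrofuran-2(3H)-one, via aldol adduct 6 (not isolated), via mesylate 7 (not isolated)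
Conditions: LiN(i-Pr)2, THF, −78 °C; then 5; then MsCl, −78 → 0 °C; then DBU, 23 °C
Reagents that add atoms: none
Why: Lithium enolate aldol addition, in situ mesylation and E1cB elimination (aldol condensation) give the thermodynamically preferred (E)-alkylidene lactone, which places the C2 chain cis to C9 as the ring-cis C1–C10 unit of the target requires.

Step 4
Reactants: 8 (3E,5S)-3-[(4E)-6-acetoxy-4-methylhex-4-en-1-ylidene]-5-[(triethylsilyloxy)methyl]dihydrofuran-2(3H)-one
Product: 9 (2R,3S,6S)-2-[(3E)-5-acetoxy-3-methylpent-3-en-1-yl]-6-[(triethylsilyloxy)methyl]-1,5-dioxaspiro[2.4]heptan-4-one (epoxide O trans to the CH2OSiEt3 group)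
Conditions: t-BuOOH, n-BuLi, THF, −78 → −20 °C
Reagents that add atoms: tert-butyl hydroperoxide (used as its lithium salt), CC(C)(C)OO
Why: Weitz–Scheffer nucleophilic epoxidation touches only the electron-poor alkylidene lactone and keeps its E geometry, and the intermediate enolate closes onto oxygen on the face anti to the C8 substituent (the facial bias known from trans-selective alkylations of such lactone enolates), so C1 and C10 are set from C8; a minor syn-face diastereomer, if formed, is removed by chromatography.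

Step 5
Reactants: 9 (2R,3S,6S)-2-[(3E)-5-acetoxy-3-methylpent-3-en-1-yl]-6-[(triethylsilyloxy)methyl]-1,5-dioxaspiro[2.4]heptan-4-one
Product: 10 (2S)-1-[(2R,3R)-3-[(3E)-5-hydroxy-3-methylpent-3-en-1-yl]-2-(hydroxymethyl)oxiran-2-yl]-3-[(triethylsilyl)oxy]propan-2-ol
Conditions: LiBH4, THF, 0 → 23 °C
Reagents that add atoms: none
Why: Borohydride ester reduction opens the activated glycidic lactone to the C14/C8 diol and cleaves the C6 acetate, leaving the hindered trisubstituted epoxide and all three stereocentres intact.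

Step 6
Reactants: 10 (2S)-1-[(2R,3R)-3-[(3E)-5-hydroxy-3-methylpent-3-en-1-yl]-2-(hydroxymethyl)oxiran-2-yl]-3-[(triethylsilyl)oxy]propan-2-ol
Product: 11 (2E)-5-[(2R,3R)-3-{(2S)-2-hydroxy-3-[(triethylsilyl)oxy]propyl}-3-(hydroxymethyl)oxiran-2-yl]-3-methylpent-2-enal
Conditions: MnO2, CH2Cl2, 23 °C
Reagents that add atoms: none
Why: MnO2 allylic oxidation is chemoselective because, after the epoxidation, the C6 hydroxyl is the only allylic alcohol left; it gives the (E)-enal.

Step 7
Reactants: 11 (2E)-5-[(2R,3R)-3-{(2S)-2-hydroxy-3-[(triethylsilyl)oxy]propyl}-3-(hydroxymethyl)oxiran-2-yl]-3-methylpent-2-enal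
Product: 13 [(2R,3R)-2-{(2S)-2,3-bis[(triethylsilyl)oxy]propyl}-3-[(3E)-3-methyl-5-oxopent-3-en-1-yl]oxiran-2-yl]methyl acetate, via monoacetate 12 (not isolated)
Conditions: AcCl, 2,4,6-collidine, CH2Cl2, −78 °C; then Et3SiCl, imidazole, 0 → 23 °C
Reagents that add atoms: acetyl chloride, CC(=O)Cl; chlorotriethylsilane, CC[Si](CC)(CC)Cl
Why: Kinetically selective acylation of the primary C14 alcohol over the secondary C8 alcohol (collidine-buffered acetyl chloride at low temperature), then silyl ether protection of the remaining C8 hydroxyl in the same flask.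

Step 8
Reactants: 13 [(2R,3R)-2-{(2S)-2,3-bis[(triethylsilyl)oxy]propyl}-3-[(3E)-3-methyl-5-oxopent-3-en-1-yl]oxiran-2-yl]methyl acetate
Product: 14 [(2R,3R)-3-[(3E)-3-methyl-5-oxopent-3-en-1-yl]-2-{(2S)-3-oxo-2-[(triethylsilyl)oxy]propyl}oxiran-2-yl]methyl acetate
Conditions: (COCl)2, DMSO, CH2Cl2, −78 → −40 °C; then Et3N, −78 → 0 °C
Reagents that add atoms: none
Why: Swern oxidation cleaves and oxidises a primary triethylsilyl ether directly to the aldehyde (oxidative desilylation via the alkoxysulfonium salt) while the secondary silyl ether at C8 survives, and the α-silyloxy aldehyde keeps its configuration at low temperature.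

Step 9
Reactants: 14 [(2R,3R)-3-[(3E)-3-methyl-5-oxopent-3-en-1-yl]-2-{(2S)-3-oxo-2-[(triethylsilyl)oxy]propyl}oxiran-2-yl]methyl acetate; 15 methyl acrylate
Product: 16 methyl (4S)-5-{(2R,3R)-2-(acetoxymethyl)-3-[(3E)-3-methyl-5-oxopent-3-en-1-yl]oxiran-2-yl}-3-hydroxy-2-methylidene-4-[(triethylsilyl)oxy]pentanoate (both C3 epimers)
Conditions: DABCO (1 equiv), 15 (excess, neat), MeOH (cat.), 23 °C, 3–5 d
Reagents that add atoms: none
Why: Morita–Baylis–Hillman reaction: the DABCO–acrylate zwitterion adds to the electrophilic saturated α-silyloxy aldehyde and not to the β,β-disubstituted enal, and the new carbinol centre (C7, mixture) is erased in the next step.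

Step 10
Reactants: 16 methyl (4S)-5-{(2R,3R)-2-(acetoxymethyl)-3-[(3E)-3-methyl-5-oxopent-3-en-1-yl]oxiran-2-yl}-3-hydroxy-2-methylidene-4-[(triethylsilyl)oxy]pentanoate
Product: 18 methyl (2Z,4S)-5-{(2R,3R)-2-(acetoxymethyl)-3-[(3E)-3-methyl-5-oxopent-3-en-1-yl]oxiran-2-yl}-2-(bromomethyl)-4-[(triethylsilyl)oxy]pent-2-enoate, via allylic mesylate 17 (not isolated)
Conditions: Ms2O, i-Pr2NEt, CH2Cl2, −20 °C; then LiBr, THF, 0 °C
Reagents that add atoms: lithium bromide, [Li+].[Br-]
Why: Mesylation and SN2′ displacement by bromide (allylic transposition of a Baylis–Hillman adduct) give the conjugated primary bromide as the favoured Z isomer (C8 cis to CH2Br) from both C7 epimers.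

Step 11
Reactants: 18 methyl (2Z,4S)-5-{(2R,3R)-2-(acetoxymethyl)-3-[(3E)-3-methyl-5-oxopent-3-en-1-yl]oxiran-2-yl}-2-(bromomethyl)-4-[(triethylsilyl)oxy]pent-2-enoate
Product: 20 14-acetoxy-1β,10β-epoxy-8α-(triethylsilyloxy)germacra-4E,11(13)-dien-6α,12-olide, via hydroxy ester 19 (not isolated)
Conditions: 4CzIPN (2 mol %), CrCl3(THF)3 (10 mol %), Hantzsch ester (1.5 equiv), 2,6-lutidine (1.2 equiv), DMF, 450 nm LEDs, 23 °C, slow addition of 18 (final 0.003 M); then PPTS (cat.), CH2Cl2, 23 °C
Reagents that add atoms: none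
Why: Proposed new method: photoexcited 4CzIPN is quenched by the Hantzsch ester and its radical anion reduces both the allylic bromide (to the 2-(methoxycarbonyl)allyl radical) and trivalent chromium (to divalent chromium), which captures the radical as a catalytic allylchromium species that adds through C7 to the C6 aldehyde in a closed chair transition state, after which lutidinium protonolysis of the chromium alkoxide turns the catalyst over and the hydroxy ester lactonises; C7 and C6 are set from C8 because H8 eclipses the allyl unit and the aldehyde approaches anti to the bulky C8 silyloxy group, while the ring-cis C9–C10–C1 tether is expected to hold C5 and C8 pseudo-equatorial and so give the anti (trans-lactone) adduct; the closest known reactions are the stoichiometric CrCl2 Nozaki–Hiyama–Kishi macrocyclisation of ω-formyl 2-(bromomethyl)enoates and the intermolecular photoredox/chromium dual-catalytic allylation of aldehydes, neither shown for a ten-membered ring closure with in situ lactonisation.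

Step 12
Reactants: 20 14-acetoxy-1β,10β-epoxy-8α-(triethylsilyloxy)germacra-4E,11(13)-dien-6α,12-olide
Product: 21 14-acetoxy-1β,10β-epoxy-8α-hydroxygermacra-4E,11(13)-dien-6α,12-olide
Conditions: HF·pyridine, pyridine, THF, 0 °C
Reagents that add atoms: none
Why: Buffered fluoride-mediated desilylation removes the secondary silyl ether without opening the epoxide and without the base-induced translactonisation to the 8,12-olide that a free alkoxide would allow.

Step 13
Reactants: 21 14-acetoxy-1β,10β-epoxy-8α-hydroxygermacra-4E,11(13)-dien-6α,12-olide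
Product: 22 14-acetoxy-1β,10β-epoxy-8α-(methacryloyloxy)germacra-4E,11(13)-dien-6α,12-olide (CNP0150481.4)
Conditions: methacrylic anhydride, Et3N, DMAP (cat.), CH2Cl2, 0 °C
Reagents that add atoms: methacrylic anhydride, C=C(C)C(=O)OC(=O)C(C)=C
Why: DMAP-catalysed O-acylation of the secondary C8 alcohol proceeds with retention at C8 and completes the target.

## Compound list

1 | (S)-5-(hydroxymethyl)dihydrofuran-2(3H)-one | OC[C@@H]1CCC(=O)O1 | starting material
2 | (S)-5-[(triethylsilyloxy)methyl]dihydrofuran-2(3H)-one | CC[Si](CC)(CC)OC[C@@H]1CCC(=O)O1 | intermediate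
3 | geranyl acetate, (2E)-3,7-dimethylocta-2,6-dien-1-yl acetate | CC(C)=CCC/C(C)=C/COC(C)=O | starting material
4 | 5-[(3E)-5-acetoxy-3-methylpent-3-en-1-yl]-3,3-dimethyl-1,2,4-trioxolane (ozonide) | CC1(C)OOC(CC/C(C)=C/COC(C)=O)O1 | intermediate (not isolated)
5 | (2E)-3-methyl-6-oxohex-2-en-1-yl acetate | O=CCC/C(C)=C/COC(C)=O | intermediate
6 | (5S)-3-[(4E)-6-acetoxy-1-hydroxy-4-methylhex-4-en-1-yl]-5-[(triethylsilyloxy)methyl]dihydrofuran-2(3H)-one (aldol adduct, mixture at the two new centres) | CC[Si](CC)(CC)OC[C@@H]1CC(C(O)CC/C(C)=C/COC(C)=O)C(=O)O1 | intermediate (not isolated)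
7 | (5S)-3-[(4E)-6-acetoxy-4-methyl-1-(methylsulfonyloxy)hex-4-en-1-yl]-5-[(triethylsilyloxy)methyl]dihydrofuran-2(3H)-one (mesylate) | CC[Si](CC)(CC)OC[C@@H]1CC(C(OS(C)(=O)=O)CC/C(C)=C/COC(C)=O)C(=O)O1 | intermediate (not isolated)
8 | (3E,5S)-3-[(4E)-6-acetoxy-4-methylhex-4-en-1-ylidene]-5-[(triethylsilyloxy)methyl]dihydrofuran-2(3H)-one | CC[Si](CC)(CC)OC[C@@H]1C/C(=C\CC/C(C)=C/COC(C)=O)C(=O)O1 | intermediate
9 | (2R,3S,6S)-2-[(3E)-5-acetoxy-3-methylpent-3-en-1-yl]-6-[(triethylsilyloxy)methyl]-1,5-dioxaspiro[2.4]heptan-4-one | CC[Si](CC)(CC)OC[C@@H]1C[C@@]2(O[C@@H]2CC/C(C)=C/COC(C)=O)C(=O)O1 | intermediate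
10 | (2S)-1-[(2R,3R)-3-[(3E)-5-hydroxy-3-methylpent-3-en-1-yl]-2-(hydroxymethyl)oxiran-2-yl]-3-[(triethylsilyl)oxy]propan-2-ol | CC[Si](CC)(CC)OC[C@@H](O)C[C@]1(CO)O[C@@H]1CC/C(C)=C/CO | intermediate
11 | (2E)-5-[(2R,3R)-3-{(2S)-2-hydroxy-3-[(triethylsilyl)oxy]propyl}-3-(hydroxymethyl)oxiran-2-yl]-3-methylpent-2-enal | CC[Si](CC)(CC)OC[C@@H](O)C[C@]1(CO)O[C@@H]1CC/C(C)=C/C=O | intermediate
12 | [(2R,3R)-2-{(2S)-2-hydroxy-3-[(triethylsilyl)oxy]propyl}-3-[(3E)-3-methyl-5-oxopent-3-en-1-yl]oxiran-2-yl]methyl acetate (monoacetate) | CC[Si](CC)(CC)OC[C@@H](O)C[C@]1(COC(C)=O)O[C@@H]1CC/C(C)=C/C=O | intermediate (not isolated)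
13 | [(2R,3R)-2-{(2S)-2,3-bis[(triethylsilyl)oxy]propyl}-3-[(3E)-3-methyl-5-oxopent-3-en-1-yl]oxiran-2-yl]methyl acetate | CC[Si](CC)(CC)OC[C@@H](O[Si](CC)(CC)CC)C[C@]1(COC(C)=O)O[C@@H]1CC/C(C)=C/C=O | intermediate
14 | [(2R,3R)-3-[(3E)-3-methyl-5-oxopent-3-en-1-yl]-2-{(2S)-3-oxo-2-[(triethylsilyl)oxy]propyl}oxiran-2-yl]methyl acetate | O=C[C@@H](O[Si](CC)(CC)CC)C[C@]1(COC(C)=O)O[C@@H]1CC/C(C)=C/C=O | intermediate
15 | methyl acrylate | C=CC(=O)OC | starting material
16 | methyl (4S)-5-{(2R,3R)-2-(acetoxymethyl)-3-[(3E)-3-methyl-5-oxopent-3-en-1-yl]oxiran-2-yl}-3-hydroxy-2-methylidene-4-[(triethylsilyl)oxy]pentanoate (C3 epimers) | C=C(C(=O)OC)C(O)[C@@H](O[Si](CC)(CC)CC)C[C@]1(COC(C)=O)O[C@@H]1CC/C(C)=C/C=O | intermediate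
17 | methyl (4S)-5-{(2R,3R)-2-(acetoxymethyl)-3-[(3E)-3-methyl-5-oxopent-3-en-1-yl]oxiran-2-yl}-2-methylidene-3-(methylsulfonyloxy)-4-[(triethylsilyl)oxy]pentanoate (allylic mesylate) | C=C(C(=O)OC)C(OS(C)(=O)=O)[C@@H](O[Si](CC)(CC)CC)C[C@]1(COC(C)=O)O[C@@H]1CC/C(C)=C/C=O | intermediate (not isolated)
18 | methyl (2Z,4S)-5-{(2R,3R)-2-(acetoxymethyl)-3-[(3E)-3-methyl-5-oxopent-3-en-1-yl]oxiran-2-yl}-2-(bromomethyl)-4-[(triethylsilyl)oxy]pent-2-enoate | BrC/C(C(=O)OC)=C\[C@@H](O[Si](CC)(CC)CC)C[C@]1(COC(C)=O)O[C@@H]1CC/C(C)=C/C=O | intermediate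
19 | methyl 14-acetoxy-1β,10β-epoxy-6α-hydroxy-8α-(triethylsilyloxy)germacra-4E,11(13)-dien-12-oate (hydroxy ester) | CC[Si](CC)(CC)O[C@H]1C[C@]2(COC(C)=O)O[C@@H]2CC/C(C)=C/[C@@H](O)[C@@H]1C(=C)C(=O)OC | intermediate (not isolated)
20 | 14-acetoxy-1β,10β-epoxy-8α-(triethylsilyloxy)germacra-4E,11(13)-dien-6α,12-olide | CC[Si](CC)(CC)O[C@H]1C[C@]2(COC(C)=O)O[C@@H]2CC/C(C)=C/[C@H]2OC(=O)C(=C)[C@H]12 | intermediate
21 | 14-acetoxy-1β,10β-epoxy-8α-hydroxygermacra-4E,11(13)-dien-6α,12-olide | O[C@H]1C[C@]2(COC(C)=O)O[C@@H]2CC/C(C)=C/[C@H]2OC(=O)C(=C)[C@H]12 | intermediate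
22 | 14-acetoxy-1β,10β-epoxy-8α-(methacryloyloxy)germacra-4E,11(13)-dien-6α,12-olide, (1R,6R,7R,8S,10R) | C=C(C)C(=O)O[C@H]1C[C@]2(COC(C)=O)O[C@@H]2CC/C(C)=C/[C@H]2OC(=O)C(=C)[C@H]12 | target

## Step count and risks

Total: 13 steps. Longest linear sequence: 12 steps (from 1 through steps 1 and 3–13; the geranyl acetate branch, steps 2–13, is equally long).

The three steps most likely to fail:

**Step 11 (proposed new step).** The risks are slow turnover of the chromium alkoxide at high dilution, the C6/C7 diastereoselectivity (cis- versus trans-lactone, and the sense relative to C8), and survival of the epoxide. The fallback sets out from 18 and comes back to the route at 20. It is the known stoichiometric Nozaki–Hiyama–Kishi macrocyclisation: 18 is added slowly to CrCl2 (8 equiv) in degassed DMF/THF at 23 °C in the dark (final 0.002 M). The allylchromium reagent forms thermally and gives hydroxy ester 19 after aqueous work-up, which is closed to 20 with PPTS in CH2Cl2. No photocatalyst or light is used. New compounds on the way: none F0.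

**Step 9.** The amine-catalysed reaction of the hindered α-silyloxy aldehyde may be slow, may erode C8, or may touch the enal. The fallback sets out from 14 and comes back at 16. It is a vinylalumination: methyl propiolate is hydroaluminated with i-Bu2AlH/N-methylmorpholine N-oxide (THF, 0 °C) to the [1-(methoxycarbonyl)vinyl]aluminium reagent. This adds 1,2 to the more electrophilic saturated α-silyloxy aldehyde of 14 at −78 °C and gives 16 directly, in hours and without amine base. New compounds on the way: none F0.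

**Step 8.** The oxidative desilylation may be incomplete or may attack the secondary silyl ether or the epoxide. The fallback sets out from 13 and comes back at 14. The primary triethylsilyl ether is solvolysed selectively (PPTS, MeOH/CH2Cl2, −10 °C) to the primary alcohol [(2R,3R)-2-{(2S)-3-hydroxy-2-[(triethylsilyl)oxy]propyl}-3-[(3E)-3-methyl-5-oxopent-3-en-1-yl]oxiran-2-yl]methyl acetate F1. F1 is then oxidised with Dess–Martin periodinane/NaHCO3 (CH2Cl2, 0 °C) to 14.

## Further compounds

F0 | step 11 | none | none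
F0 | step 9 | none | none
F1 | step 8 | [(2R,3R)-2-{(2S)-3-hydroxy-2-[(triethylsilyl)oxy]propyl}-3-[(3E)-3-methyl-5-oxopent-3-en-1-yl]oxiran-2-yl]methyl acetate | OC[C@@H](O[Si](CC)(CC)CC)C[C@]1(COC(C)=O)O[C@@H]1CC/C(C)=C/C=O
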